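**Assumptions:** The target has no stereocentres (the CMe2 carbon carries two identical methyls), so there is no enantiomer issue. 2-(Allyloxy)phenol and 2',4'-dihydroxy-6'-methoxyacetophenone are taken as commercially available.

## Retrosynthesis
1. The last step removes two allyl ethers (7-OH and 3'-OH) from the bis-allyl isoflavone.
2. The isoflavone C3–C1' bond is made by Suzuki coupling of a 3-iodochromone with a dimethylchromene-aryl boronate.
3. The chromone ring is formed from an o-hydroxyaryl enaminone by I2-mediated iodocyclisation, which also installs the 3-iodo group.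
4. The 2,2-dimethyl-2H-chromene ring is formed by a phenol + prenal annulation on a para-bromo-blocked mono-allyl catechol.
5. Both aryl fragments come from simple commercial phenols, and allyl is used for both phenols so that one neutral Pd(0) step frees them without touching the 5-OMe, the chromene alkene or the chromone.

## Forward synthesis

**Step 1**
Reactants: 1 (2-(allyloxy)phenol) + 2 (N-bromosuccinimide)
Product: 3 (2-(allyloxy)-4-bromophenol)
Conditions: NBS (1.0 equiv), CH2Cl2, 0 °C, 1 h
Reagents that add atoms: NBS, O=C1CCC(=O)N1Br (Br is delivered to the ring)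
Why: Electrophilic aromatic bromination goes para to the free OH, the strongest donor, which places Br meta to the O-allyl group. This blocks the para position so the later annulation can only occur ortho.

**Step 2**
Reactants: 3 + 4 (3-methylbut-2-enal, prenal) + 5 (phenylboronic acid)
Product: 6 (8-(allyloxy)-6-bromo-2,2-dimethyl-2H-chromene)
Conditions: 4 (3 equiv), 5 (1 equiv), cat. propionic acid, toluene, reflux, Dean–Stark, 12 h
Reagents that add atoms: prenal, CC(C)=CC=O (supplies the C5 CH=CH–CMe2 unit). PhB(OH)2 is a transient mediator and no atoms remain, so none.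
Why: The phenol forms an aryl boronate that directs ortho C–C condensation with prenal. Oxa-6π electrocyclisation of the resulting o-quinone methide then gives the 2,2-dimethyl-2H-chromene (phenol–enal annulation, Kaufman-type). Only C6 of the phenol is free, so regiochemistry is unambiguous.

**Step 3**
Reactants: 6 + 7 (bis(pinacolato)diboron)
Product: 8 (2-(8-(allyloxy)-2,2-dimethyl-2H-chromen-6-yl)-4,4,5,5-tetramethyl-1,3,2-dioxaborolane)
Conditions: 7 (1.2 equiv), Pd(dppf)Cl2 (5 mol %), KOAc (3 equiv), dioxane, 90 °C, 6 h
Reagents that add atoms: B2pin2, CC1(C)OB(OC1(C)C)B1OC(C)(C)C(C)(C)O1 (supplies Bpin)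
Why: Miyaura borylation converts the aryl bromide to the boronic ester. The mild base leaves the allyl ether and the chromene alkene intact.

**Step 4**
Reactants: 9 (2',4'-dihydroxy-6'-methoxyacetophenone) + 10 (allyl bromide)
Product: 11 (1-(4-(allyloxy)-2-hydroxy-6-methoxyphenyl)ethan-1-one)
Conditions: 10 (1.05 equiv), K2CO3 (1.5 equiv), acetone, 55 °C, 8 h
Reagents that add atoms: allyl bromide, C=CCBr (supplies the allyl group)
Why: Williamson etherification is selective for the 4-OH because the 2-OH is locked in a hydrogen bond to the carbonyl and the 4-OH is the more acidic and more accessible phenol.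

**Step 5**
Reactants: 11 + 12 (N,N-dimethylformamide dimethyl acetal)
Product: 13 ((E)-1-(4-(allyloxy)-2-hydroxy-6-methoxyphenyl)-3-(dimethylamino)prop-2-en-1-one)
Conditions: 12 (3 equiv), toluene, 110 °C, 6 h
Reagents that add atoms: DMF-DMA, COC(OC)N(C)C (supplies the =CH–NMe2 carbon)
Why: The methyl ketone condenses with the formamide acetal to give the push–pull enaminone, with loss of MeOH.

**Step 6**
Reactants: 13 + 14 (iodine)
Product: 15 (7-(allyloxy)-3-iodo-5-methoxy-4H-chromen-4-one)
Conditions: I2 (1.5 equiv), CHCl3, rt, 3 h
Reagents that add atoms: I2, II (supplies the 3-iodo substituent)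
Why: Iodination at the enaminone α-carbon is followed by intramolecular attack of the 2-OH and loss of HNMe2. This closes the γ-pyrone and installs the iodide in one step (iodocyclisation).

**Step 7**
Reactants: 15 + 8
Product: 16 (7-(allyloxy)-3-(8-(allyloxy)-2,2-dimethyl-2H-chromen-6-yl)-5-methoxy-4H-chromen-4-one)
Conditions: Pd(PPh3)4 (5 mol %), 2 M aq. Na2CO3, DME, 80 °C, 8 h
Reagents that add atoms: none (the iodide and Bpin are lost; the aryl group is transferred)
Why: Suzuki–Miyaura coupling joins the electron-poor vinyl iodide C3 to the aryl boronate. No stereocentre is formed. Aryl–allyl ethers survive because oxidative addition into the C–I bond is much faster than allyl ionisation.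

**Step 8**
Reactants: 16
Product: 17 (Glycyrrhizaisoflavone B)
Conditions: Pd(PPh3)4 (5 mol %), K2CO3 (3 equiv), MeOH, rt, 2 h
Reagents that add atoms: none (the allyl groups leave as allyl methyl ether)
Why: Pd(0) ionises the aryl allyl ethers to π-allyl-Pd, which MeOH/methoxide scavenges. Both phenols are released under near-neutral conditions that leave the 5-OMe, the chromene alkene and the chromone untouched.

## Compound list
1 | 2-(allyloxy)phenol | C=CCOc1ccccc1O | starting material
2 | N-bromosuccinimide | O=C1CCC(=O)N1Br | reagent
3 | 2-(allyloxy)-4-bromophenol | C=CCOc1cc(Br)ccc1O | intermediate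
4 | 3-methylbut-2-enal (prenal) | CC(C)=CC=O | starting material
5 | phenylboronic acid | OB(O)c1ccccc1 | reagent (mediator)
6 | 8-(allyloxy)-6-bromo-2,2-dimethyl-2H-chromene | C=CCOc1cc(Br)cc2C=CC(C)(C)Oc12 | intermediate
7 | bis(pinacolato)diboron | CC1(C)OB(OC1(C)C)B1OC(C)(C)C(C)(C)O1 | reagent
8 | 8-(allyloxy)-2,2-dimethyl-2H-chromen-6-yl pinacol boronate | C=CCOc1cc(B2OC(C)(C)C(C)(C)O2)cc2C=CC(C)(C)Oc12 | intermediate
9 | 2',4'-dihydroxy-6'-methoxyacetophenone | CC(=O)c1c(O)cc(O)cc1OC | starting material
10 | allyl bromide | C=CCBr | reagent
11 | 1-(4-(allyloxy)-2-hydroxy-6-methoxyphenyl)ethanone | CC(=O)c1c(O)cc(OCC=C)cc1OC | intermediate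
12 | DMF dimethyl acetal | COC(OC)N(C)C | reagent
13 | (E)-enaminone | CN(C)/C=C/C(=O)c1c(O)cc(OCC=C)cc1OC | intermediate
14 | iodine | II | reagent
15 | 7-(allyloxy)-3-iodo-5-methoxychromone | COc1cc(OCC=C)cc2occ(I)c(=O)c12 | intermediate
16 | bis-allyl isoflavone | COc1cc(OCC=C)cc2occ(-c3cc(OCC=C)c4OC(C)(C)C=Cc4c3)c(=O)c12 | intermediate
17 | Glycyrrhizaisoflavone B (achiral) | COc1cc(O)cc2occ(-c3cc(O)c4c(c3)C=CC(C)(C)O4)c(=O)c12 | target

## Totals
Total steps: 8. Longest linear sequence: 5 steps (1→3→6→8→16→17, or 9→11→13→15→16→17).

## Three steps most likely to fail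
1. **Step 2 (chromene annulation):** Yields are often moderate, and prenal can oligomerise.
   Fallback: make the propargyl ether of 3 with 3-chloro-3-methylbut-1-yne, K2CO3/KI, acetone, then cyclise it by thermal Claisen/6π closure in PhNEt2 at about 200 °C. This is a different bond-forming logic.
2. **Step 6 (iodocyclisation):** I2 could add to the allyl alkene or iodinate the electron-rich A-ring.
   Fallback: build the isoflavone by a deoxybenzoin route instead. Acylate 11 (or its 7-OMOM analogue) with an arylacetic acid bearing the dimethylchromene, then close the ring with DMF/MsCl/BF3·Et2O, with no iodochromone or Suzuki coupling.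
3. **Step 8 (Pd deallylation):** The chromone C2 may be attacked by MeO⁻, or Pd may interact with the chromene alkene.
   Fallback: replace the allyl groups with MOM ethers. Make the B-ring phenol by the Dakin route from 4-bromo-2-(MOM-O)benzaldehyde, use 7-OMOM, and remove both MOM groups in one step with mild HCl/MeOH.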